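**Retrosynthetic overview**
1. Numbering used throughout (eudesmane): ring A = C1–C2–C3–C4–C5–C10, ring B = C5–C6–C7–C8–C9–C10; C10 is the quaternary, methyl-bearing fusion carbon, C5=C6 the ring alkene, C7 carries the acrylate, C3 the angelate, C4 the tertiary alcohol.
2. End game: the methyl acrylate comes from a 7-isopropenyl group (allylic oxidation, then CHO to CO2Me); the C4 carbinol from methyl addition to a C4 ketone; the C3 angelate from SN2 displacement on an α′-bromo enone.
3. Key disconnection: the enone C4(=O)–C5=C6 is opened at C5–C6 (aldol retron, C6 at the aldehyde level) and at C9–C10 (conjugate-addition retron), leading back to commercial 3-methylcyclohex-2-en-1-one (ring A) and an acyclic C6–C9 chain that already carries C7.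
4. Enabling feature: the carbinol carbon C4 of ring A stands 1,3 to the quaternary C10, so ring A is a latent 3-methylcyclohexenone; conjugate addition at C10 creates the enolate at C5, the one carbon from which C6 can close ring B as a six-membered ring, and dehydration leaves the C5=C6 alkene of the target.
5. Ring order: ring A is bought; ring B is formed in step 4; C7 is set in step 3, C10 in step 4, C3 and C4 afterwards under control of the angular methyl group.

Key step: step 4

Remark: the absolute sense of induction in steps 3 and 4 is fixed by the choice of ligand enantiomer (both enantiomers of each ligand class are accessible); α/β descriptors refer to the eudesmane numbering above, with the C10 methyl group β.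

Step 1
Reactants: 1 (E)-4,4-dimethoxybut-2-enal
Product: 2 (E)-4,4-dimethoxybut-2-en-1-ol
Conditions: NaBH4, MeOH, 0 °C
Reagents that add atoms: none
Why: Borohydride 1,2-reduction of the enal (carbonyl reduction) should give the allylic alcohol without touching the acetal or the (E)-alkene; no stereocentre is formed.

Step 2
Reactants: 2 (E)-4,4-dimethoxybut-2-en-1-ol
Product: 3 diethyl (E)-4,4-dimethoxybut-2-en-1-yl phosphate
Conditions: ClP(O)(OEt)2, pyridine, DMAP (cat.), CH2Cl2, 0 °C to rt
Reagents that add atoms: diethyl chlorophosphate CCOP(=O)(Cl)OCC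
Why: O-Phosphorylation of the primary allylic alcohol under mild base installs the leaving group for the SN2′ step and leaves the acid-sensitive acetal intact.

Step 3
Reactants: 3 diethyl (E)-4,4-dimethoxybut-2-en-1-yl phosphate; 4 4,4,5,5-tetramethyl-2-(prop-1-en-2-yl)-1,3,2-dioxaborolane
Product: 5 (S)-3-(dimethoxymethyl)-2-methylpenta-1,4-diene
Conditions: CuCl (5 mol %), chiral sulfonate-bearing imidazolinium salt (NHC precursor, 5.5 mol %), NaOMe (1.5 equiv), THF, 60 °C
Reagents that add atoms: none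
Why: NHC–copper-catalysed enantioselective allylic substitution with an alkenylboronate (SN2′, branched-selective) should deliver the isopropenyl group to the γ-carbon, and the chiral NHC ligand (enantiomer chosen for the (S) product) sets the C7 stereocentre.

Step 4
Reactants: 5 (S)-3-(dimethoxymethyl)-2-methylpenta-1,4-diene; 6 3-methylcyclohex-2-en-1-one
Product: 10 (4aR,7R)-4a-methyl-7-(prop-1-en-2-yl)-3,4,4a,5,6,7-hexahydronaphthalen-1(2H)-one, via alkylzirconocene chloride 7 (not isolated), via trimethylsilyl enol ether 8 (not isolated), via β-methoxy ketone 9 (not isolated)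
Conditions: Cp2ZrHCl (1.05 equiv), CH2Cl2, rt; then 6, CuCl/AgNTf2 (10 mol %), BINOL-derived phosphoramidite ligand (10 mol %), Me3SiCl, Et2O, rt; then Me3SiOTf (0.3 equiv), CH2Cl2, −78 °C; then DBU, −78 °C to rt
Reagents that add atoms: none
Why: Cp2ZrHCl hydrometalates only the monosubstituted vinyl group of 5 (the 1,1-disubstituted isopropenyl group reacts far more slowly), and after transmetalation to the chiral phosphoramidite–copper catalyst the primary alkyl group adds 1,4 to 6, the ligand-controlled face selection creating the quaternary carbon C10 with (R) configuration while Me3SiCl traps the enolate regiospecifically as enol ether 8 (nucleophilic carbon = C5). Me3SiOTf then ionises the dimethyl acetal to an oxocarbenium ion at C6, which 8 captures in a 6-(enolexo)-exo-trig Mukaiyama-type closure that forms the C5–C6 bond and ring B (β-methoxy ketone 9), and DBU-induced E1cB loss of methanol installs the C5=C6 double bond of the target. The closest known reaction types are the copper-catalysed asymmetric conjugate addition of alkylzirconocenes to 3-methylcyclohex-2-en-1-one, the intramolecular Mukaiyama aldol reaction of silyl enol ethers with acetals, and tandem conjugate addition–aldol annulations. The C7 stereocentre of 5 is carried through unchanged because the C6 aldehyde is never free and the C–C bond formation runs at −78 °C, and the transient stereocentres at C5 and C6 are erased by the elimination. The step needs closure at C5 and not at C3: this is secured because the conjugate addition itself writes the enol ether at C4=C5 and only C5 can reach C6 through a six-membered transition state. Should C7 epimerise at the enone stage, the required 7β (pseudo-equatorial) epimer is also the thermodynamically preferred one.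

Step 5
Reactants: 10 (4aR,7R)-4a-methyl-7-(prop-1-en-2-yl)-3,4,4a,5,6,7-hexahydronaphthalen-1(2H)-one
Product: 12 (2R,4aS,7R)-2-bromo-4a-methyl-7-(prop-1-en-2-yl)-3,4,4a,5,6,7-hexahydronaphthalen-1(2H)-one, via trimethylsilyl dienol ether 11 (not isolated)
Conditions: LiN(iPr)2, THF, −78 °C; Me3SiCl; then N-bromosuccinimide, THF, −78 °C to 0 °C
Reagents that add atoms: N-bromosuccinimide O=C1CCC(=O)N1Br
Why: Kinetic deprotonation at C3 (α′; the tertiary γ-hydrogen at C7 is removed more slowly) and silylation give the cross-conjugated silyl dienol ether, which N-bromosuccinimide brominates at C3 by stereoelectronically preferred axial attack from the α-face (α-halogenation of a silyl enol ether), giving the axial 3α-bromide.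

Step 6
Reactants: 12 (2R,4aS,7R)-2-bromo-4a-methyl-7-(prop-1-en-2-yl)-3,4,4a,5,6,7-hexahydronaphthalen-1(2H)-one; 13 angelic acid, (Z)-2-methylbut-2-enoic acid
Product: 14 (2S,4aS,7R)-4a-methyl-1-oxo-7-(prop-1-en-2-yl)-1,2,3,4,4a,5,6,7-octahydronaphthalen-2-yl (2Z)-2-methylbut-2-enoate
Conditions: 13 (1.5 equiv), Cs2CO3 (0.75 equiv), DMF, rt
Reagents that add atoms: none
Why: SN2 displacement of the activated α-keto bromide by cesium angelate (carboxylate alkylation) inverts C3 to the equatorial 3β-ester, which is also the thermodynamically preferred epimer, and the weakly basic conditions should leave the (Z)-geometry of the angelate and C7 untouched.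

Step 7
Reactants: 14 (2S,4aS,7R)-4a-methyl-1-oxo-7-(prop-1-en-2-yl)-1,2,3,4,4a,5,6,7-octahydronaphthalen-2-yl (2Z)-2-methylbut-2-enoate
Product: 15 (1R,2S,4aS,7R)-1-hydroxy-1,4a-dimethyl-7-(prop-1-en-2-yl)-1,2,3,4,4a,5,6,7-octahydronaphthalen-2-yl (2Z)-2-methylbut-2-enoate
Conditions: CeCl3 (anhydrous), MeLi, THF, −78 °C; aq. NH4Cl
Reagents that add atoms: methyllithium [Li]C
Why: The organocerium reagent adds 1,2 to the ketone chemoselectively over the enone β-position and the ester (organocerium carbonyl addition), and it attacks C4 from the α-face because the β-face is blocked by the pseudo-axial C10 methyl group, which gives the 4β-hydroxy-4α-methyl carbinol cis to the 3β-ester.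

Step 8
Reactants: 15 (1R,2S,4aS,7R)-1-hydroxy-1,4a-dimethyl-7-(prop-1-en-2-yl)-1,2,3,4,4a,5,6,7-octahydronaphthalen-2-yl (2Z)-2-methylbut-2-enoate
Product: 16 (1R,2S,4aS,7R)-1-hydroxy-7-(3-hydroxyprop-1-en-2-yl)-1,4a-dimethyl-1,2,3,4,4a,5,6,7-octahydronaphthalen-2-yl (2Z)-2-methylbut-2-enoate
Conditions: SeO2 (cat.), t-BuOOH, CH2Cl2, 0 °C to rt
Reagents that add atoms: tert-butyl hydroperoxide CC(C)(C)OO; selenium dioxide O=[Se]=O
Why: Riley-type selenium dioxide allylic oxidation (ene reaction then [2,3]-sigmatropic shift) should oxidise the methyl group of the 1,1-disubstituted alkene in preference to the methine C7–H, while the C5=C6 alkene has no hydrogen on the allylic carbons of its disubstituted end and the angelate alkene is electron-poor.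

Step 9
Reactants: 16 (1R,2S,4aS,7R)-1-hydroxy-7-(3-hydroxyprop-1-en-2-yl)-1,4a-dimethyl-1,2,3,4,4a,5,6,7-octahydronaphthalen-2-yl (2Z)-2-methylbut-2-enoate
Product: 17 (1R,2S,4aS,7R)-1-hydroxy-1,4a-dimethyl-7-(3-oxoprop-1-en-2-yl)-1,2,3,4,4a,5,6,7-octahydronaphthalen-2-yl (2Z)-2-methylbut-2-enoate
Conditions: MnO2, CH2Cl2, rt
Reagents that add atoms: none
Why: MnO2 oxidises only the primary allylic alcohol to the 2-substituted acrolein (allylic alcohol oxidation) and cannot oxidise the tertiary allylic alcohol.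

Step 10
Reactants: 17 (1R,2S,4aS,7R)-1-hydroxy-1,4a-dimethyl-7-(3-oxoprop-1-en-2-yl)-1,2,3,4,4a,5,6,7-octahydronaphthalen-2-yl (2Z)-2-methylbut-2-enoate
Product: 18 2-[(2R,4aS,7S,8R)-8-hydroxy-4a,8-dimethyl-7-{[(2Z)-2-methylbut-2-enoyl]oxy}-2,3,4,4a,5,6,7,8-octahydronaphthalen-2-yl]prop-2-enoic acid
Conditions: NaClO2, NaH2PO4, 2-methylbut-2-ene, t-BuOH/H2O, 0 °C to rt
Reagents that add atoms: sodium chlorite [Na+].[O-]Cl=O
Why: Pinnick oxidation converts the enal to the acrylic acid under buffered conditions that leave the alkenes, the tertiary allylic alcohol and C7 untouched, the alkene scavenger removing hypochlorous acid.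

Step 11
Reactants: 18 2-[(2R,4aS,7S,8R)-8-hydroxy-4a,8-dimethyl-7-{[(2Z)-2-methylbut-2-enoyl]oxy}-2,3,4,4a,5,6,7,8-octahydronaphthalen-2-yl]prop-2-enoic acid
Product: 19 methyl 2-[(2R,4aS,7S,8R)-8-hydroxy-4a,8-dimethyl-7-{[(2Z)-2-methylbut-2-enoyl]oxy}-2,3,4,4a,5,6,7,8-octahydronaphthalen-2-yl]prop-2-enoate
Conditions: Me3SiCHN2, MeOH/toluene, 0 °C
Reagents that add atoms: trimethylsilyldiazomethane C[Si](C)(C)C=[N+]=[N-]
Why: O-Methylation of the carboxylic acid with trimethylsilyldiazomethane (diazoalkane esterification) is neutral and fast, so neither the angelate geometry nor the tertiary allylic alcohol should be affected.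

**Compound list**
1 | (E)-4,4-dimethoxybut-2-enal (fumaraldehyde mono(dimethyl acetal)) | O=C/C=C/C(OC)OC | starting material
2 | (E)-4,4-dimethoxybut-2-en-1-ol | OC/C=C/C(OC)OC | intermediate
3 | diethyl (E)-4,4-dimethoxybut-2-en-1-yl phosphate | CCOP(=O)(OCC)OC/C=C/C(OC)OC | intermediate
4 | 4,4,5,5-tetramethyl-2-(prop-1-en-2-yl)-1,3,2-dioxaborolane (isopropenylboronic acid pinacol ester) | C=C(C)B1OC(C)(C)C(C)(C)O1 | starting material
5 | (S)-3-(dimethoxymethyl)-2-methylpenta-1,4-diene | C=C(C)[C@H](C=C)C(OC)OC | intermediate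
6 | 3-methylcyclohex-2-en-1-one | CC1=CC(=O)CCC1 | starting material
7 | chlorobis(cyclopentadienyl)[(3S)-3-(dimethoxymethyl)-4-methylpent-4-en-1-yl]zirconium | C=C(C)[C@H](CC[Zr](Cl)(C1C=CC=C1)C1C=CC=C1)C(OC)OC | intermediate
8 | {[(3R)-3-[(3S)-3-(dimethoxymethyl)-4-methylpent-4-en-1-yl]-3-methylcyclohex-1-en-1-yl]oxy}trimethylsilane | C=C(C)[C@H](CC[C@@]1(C)CCCC(O[Si](C)(C)C)=C1)C(OC)OC | intermediate
9 | (4aR,7S)-8-methoxy-4a-methyl-7-(prop-1-en-2-yl)octahydronaphthalen-1(2H)-one (epimers at C8 and C8a) | C=C(C)[C@H]1C(OC)C2[C@](C)(CCCC2=O)CC1 | intermediate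
10 | (4aR,7R)-4a-methyl-7-(prop-1-en-2-yl)-3,4,4a,5,6,7-hexahydronaphthalen-1(2H)-one | C=C(C)[C@H]1C=C2[C@](C)(CCCC2=O)CC1 | intermediate
11 | trimethyl{[(4aS,7R)-4a-methyl-7-(prop-1-en-2-yl)-3,4,4a,5,6,7-hexahydronaphthalen-1-yl]oxy}silane | C=C(C)[C@H]1C=C2[C@](C)(CCC=C2O[Si](C)(C)C)CC1 | intermediate
12 | (2R,4aS,7R)-2-bromo-4a-methyl-7-(prop-1-en-2-yl)-3,4,4a,5,6,7-hexahydronaphthalen-1(2H)-one (3α-bromide) | C=C(C)[C@H]1C=C2[C@](C)(CC[C@@H](Br)C2=O)CC1 | intermediate
13 | angelic acid, (Z)-2-methylbut-2-enoic acid | C/C=C(/C)C(=O)O | starting material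
14 | (2S,4aS,7R)-4a-methyl-1-oxo-7-(prop-1-en-2-yl)-1,2,3,4,4a,5,6,7-octahydronaphthalen-2-yl (2Z)-2-methylbut-2-enoate | C=C(C)[C@H]1C=C2[C@](C)(CC[C@H](OC(=O)/C(C)=C\C)C2=O)CC1 | intermediate
15 | (1R,2S,4aS,7R)-1-hydroxy-1,4a-dimethyl-7-(prop-1-en-2-yl)-1,2,3,4,4a,5,6,7-octahydronaphthalen-2-yl (2Z)-2-methylbut-2-enoate | C=C(C)[C@H]1C=C2[C@](C)(CC[C@H](OC(=O)/C(C)=C\C)[C@]2(C)O)CC1 | intermediate
16 | (1R,2S,4aS,7R)-1-hydroxy-7-(3-hydroxyprop-1-en-2-yl)-1,4a-dimethyl-1,2,3,4,4a,5,6,7-octahydronaphthalen-2-yl (2Z)-2-methylbut-2-enoate | C=C(CO)[C@H]1C=C2[C@](C)(CC[C@H](OC(=O)/C(C)=C\C)[C@]2(C)O)CC1 | intermediate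
17 | (1R,2S,4aS,7R)-1-hydroxy-1,4a-dimethyl-7-(3-oxoprop-1-en-2-yl)-1,2,3,4,4a,5,6,7-octahydronaphthalen-2-yl (2Z)-2-methylbut-2-enoate | C=C(C=O)[C@H]1C=C2[C@](C)(CC[C@H](OC(=O)/C(C)=C\C)[C@]2(C)O)CC1 | intermediate
18 | 2-[(2R,4aS,7S,8R)-8-hydroxy-4a,8-dimethyl-7-{[(2Z)-2-methylbut-2-enoyl]oxy}-2,3,4,4a,5,6,7,8-octahydronaphthalen-2-yl]prop-2-enoic acid | C=C(C(=O)O)[C@H]1C=C2[C@](C)(CC[C@H](OC(=O)/C(C)=C\C)[C@]2(C)O)CC1 | intermediate
19 | methyl 2-[(2R,4aS,7S,8R)-8-hydroxy-4a,8-dimethyl-7-{[(2Z)-2-methylbut-2-enoyl]oxy}-2,3,4,4a,5,6,7,8-octahydronaphthalen-2-yl]prop-2-enoate | C=C(C(=O)OC)[C@H]1C=C2[C@](C)(CC[C@H](OC(=O)/C(C)=C\C)[C@]2(C)O)CC1 | target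

**Step count and risks**
Total step count: 11. Longest linear sequence: 11 steps (1 to 19; compounds 4, 6 and 13 are bought).

Steps most likely to fail:

Step 4. Transfer of the β-branched, acetal-bearing alkyl group from zirconium to copper may be slow, which would erode enantiocontrol at C10. In the base-mediated elimination the doubly allylic C7–H may be removed, with epimerisation or migration of the side-chain double bond into conjugation. The fallback builds the quaternary centre the other way round and separates the operations. Setting out from 5, hydroboration of the vinyl group with 9-BBN and B-alkyl Suzuki–Miyaura coupling with 3-bromocyclohex-2-en-1-one (PdCl2(dppf), K3PO4, THF/DMF) should give 3-[(3S)-3-(dimethoxymethyl)-4-methylpent-4-en-1-yl]cyclohex-2-en-1-one F1. Copper-catalysed asymmetric conjugate addition of Me3Al (copper thiophene-2-carboxylate, phosphoramidite, Et2O, −30 °C) with Me3SiOTf quench of the aluminium enolate should then deliver silyl enol ether 8 in isolated form, where the route is rejoined. The Mukaiyama closure and the elimination to 10 are then run and optimised separately on purified material.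

Step 8. The selenium reagent may attack the doubly allylic C7–H instead of the methyl group, and the tertiary allylic alcohol may ionise or transpose under the mildly acidic conditions. The fallback carries the allylic oxygen from the start, setting out from 3. Copper-catalysed α-selective protoboration of commercial tert-butyldimethyl(prop-2-yn-1-yloxy)silane with bis(pinacolato)diboron and MeOH should give tert-butyldimethyl{[2-(4,4,5,5-tetramethyl-1,3,2-dioxaborolan-2-yl)prop-2-en-1-yl]oxy}silane F4. Allylic substitution of 3 with it under the conditions of step 3 should give tert-butyl{[(3S)-3-(dimethoxymethyl)-2-methylidenepent-4-en-1-yl]oxy}dimethylsilane F5. The annulation of step 4 with 6 should give (4aR,7R)-7-{3-[(tert-butyldimethylsilyl)oxy]prop-1-en-2-yl}-4a-methyl-3,4,4a,5,6,7-hexahydronaphthalen-1(2H)-one F6. Bromination as in step 5 should give (2R,4aS,7R)-2-bromo-7-{3-[(tert-butyldimethylsilyl)oxy]prop-1-en-2-yl}-4a-methyl-3,4,4a,5,6,7-hexahydronaphthalen-1(2H)-one F7. Displacement with cesium angelate as in step 6 should give (2S,4aS,7R)-7-{3-[(tert-butyldimethylsilyl)oxy]prop-1-en-2-yl}-4a-methyl-1-oxo-1,2,3,4,4a,5,6,7-octahydronaphthalen-2-yl (2Z)-2-methylbut-2-enoate F8. Methyl addition as in step 7 should give (1R,2S,4aS,7R)-7-{3-[(tert-butyldimethylsilyl)oxy]prop-1-en-2-yl}-1-hydroxy-1,4a-dimethyl-1,2,3,4,4a,5,6,7-octahydronaphthalen-2-yl (2Z)-2-methylbut-2-enoate F9. Desilylation with Bu4NF/AcOH in THF then gives 16, where the route is rejoined before the MnO2 oxidation.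

Step 7. The organometallic may attack the neighbouring angelate, or the new tertiary alkoxide may take over the acyl group (1,2-acyl migration), so that ester and carbinol end up in the wrong places. The fallback installs the angelate after the carbon–carbon bond formation, setting out from 12. Displacement with cesium acetate (DMF, rt) should give (2S,4aS,7R)-4a-methyl-1-oxo-7-(prop-1-en-2-yl)-1,2,3,4,4a,5,6,7-octahydronaphthalen-2-yl acetate F2. Excess MeLi/CeCl3 (THF, −78 °C to 0 °C) adds to the ketone from the α-face and cleaves the sacrificial acetate in the same operation, giving (1R,2S,4aS,7R)-1,4a-dimethyl-7-(prop-1-en-2-yl)-1,2,3,4,4a,5,6,7-octahydronaphthalene-1,2-diol F3. Yamaguchi esterification with 13 (2,4,6-trichlorobenzoyl chloride, Et3N, toluene; then F3, 80 °C) should acylate only the secondary hydroxyl group and give 15, where the route is rejoined.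

**Further compounds**
F1 | step 4 | 3-[(3S)-3-(dimethoxymethyl)-4-methylpent-4-en-1-yl]cyclohex-2-en-1-one | C=C(C)[C@H](CCC1=CC(=O)CCC1)C(OC)OC
F2 | step 7 | (2S,4aS,7R)-4a-methyl-1-oxo-7-(prop-1-en-2-yl)-1,2,3,4,4a,5,6,7-octahydronaphthalen-2-yl acetate | C=C(C)[C@H]1C=C2[C@](C)(CC[C@H](OC(C)=O)C2=O)CC1
F3 | step 7 | (1R,2S,4aS,7R)-1,4a-dimethyl-7-(prop-1-en-2-yl)-1,2,3,4,4a,5,6,7-octahydronaphthalene-1,2-diol | C=C(C)[C@H]1C=C2[C@](C)(CC[C@H](O)[C@]2(C)O)CC1
F4 | step 8 | tert-butyldimethyl{[2-(4,4,5,5-tetramethyl-1,3,2-dioxaborolan-2-yl)prop-2-en-1-yl]oxy}silane | C=C(CO[Si](C)(C)C(C)(C)C)B1OC(C)(C)C(C)(C)O1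
F5 | step 8 | tert-butyl{[(3S)-3-(dimethoxymethyl)-2-methylidenepent-4-en-1-yl]oxy}dimethylsilane | C=C(CO[Si](C)(C)C(C)(C)C)[C@H](C=C)C(OC)OC
F6 | step 8 | (4aR,7R)-7-{3-[(tert-butyldimethylsilyl)oxy]prop-1-en-2-yl}-4a-methyl-3,4,4a,5,6,7-hexahydronaphthalen-1(2H)-one | C=C(CO[Si](C)(C)C(C)(C)C)[C@H]1C=C2[C@](C)(CCCC2=O)CC1
F7 | step 8 | (2R,4aS,7R)-2-bromo-7-{3-[(tert-butyldimethylsilyl)oxy]prop-1-en-2-yl}-4a-methyl-3,4,4a,5,6,7-hexahydronaphthalen-1(2H)-one | C=C(CO[Si](C)(C)C(C)(C)C)[C@H]1C=C2[C@](C)(CC[C@@H](Br)C2=O)CC1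
F8 | step 8 | (2S,4aS,7R)-7-{3-[(tert-butyldimethylsilyl)oxy]prop-1-en-2-yl}-4a-methyl-1-oxo-1,2,3,4,4a,5,6,7-octahydronaphthalen-2-yl (2Z)-2-methylbut-2-enoate | C=C(CO[Si](C)(C)C(C)(C)C)[C@H]1C=C2[C@](C)(CC[C@H](OC(=O)/C(C)=C\C)C2=O)CC1
F9 | step 8 | (1R,2S,4aS,7R)-7-{3-[(tert-butyldimethylsilyl)oxy]prop-1-en-2-yl}-1-hydroxy-1,4a-dimethyl-1,2,3,4,4a,5,6,7-octahydronaphthalen-2-yl (2Z)-2-methylbut-2-enoate | C=C(CO[Si](C)(C)C(C)(C)C)[C@H]1C=C2[C@](C)(CC[C@H](OC(=O)/C(C)=C\C)[C@]2(C)O)CC1
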